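All runs come from a simulation for an exercise; the scatter is artificial.

The easy step comes first: starting material ionises by itself to intermediate, on one first-order clock.

| flask | starting material | first nucleophile | second nucleophile | remark | time |
|---|---|---|---|---|---|
| Wednesday's | 10 mM | 12 mM | 5 mM | the very flask that is asked about, followed so far |  |
| Sunday's | 20 mM | 12 mM | 5 mM | run made earlier |  |
| flask | 10 mM | 12.0 mM | 5.00 mM |  | 12 h |

- Wednesday's (time / h: other capture product / %, target / %, starting material / %): 1.00: 15, 0, 83; 2.00: 25, 4, 69; 3.00: 31, 0, 60; 4.00: 41, 3, 49; 5.00: 45, 0, 45
- Sunday's (time / h: other capture product / %, target / %, starting material / %): 1.00: 14, 1, 83; 2.00: 18, 5, 74; 3.00: 23, 6, 61; 6.00: 26, 12, 38; 12.0: 24, 7, 13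

(readings scatter by 2 percentage points)

- reactions considered so far: starting material -> intermediate; first nucleophile + intermediate <-> target; second nucleophile + intermediate -> other capture product; intermediate -> solvolysis product

- share of other capture product in other capture product plus target at 12 min
- share of other capture product in other capture product plus target at 1.5 h
- share of other capture product in other capture product plus target at 12 h
- which of other capture product and target there is more of at 12 h

Wednesday's run has 45 % of starting material left after 5.00 h, which reads as a rate constant of 0.160 /h. Sunday's run, with twice the charge, reads 0.170 /h.

Two amounts are then compared, the charges of second nucleophile and starting material. One second nucleophile makes one other capture product, so [second nucleophile]/[starting material] as charged is the capture ceiling, the most other capture product that step can give: 50.0 % for Wednesday's flask. Sunday's ceiling is 25.0 %, and its readings level off at 26 % and 24 %, the mark of a limiting reagent.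

My own reckoning for Wednesday's flask is this. Other capture product reads 88.2 % of what has ionised after 1.00 h and 81.8 % after 5.00 h, so its share of the ionised material cannot be carried forward as a constant. At that last reading, 0.500 mM of the ceiling is still open, and the clock supplies a further 3.03 mM by 12 h, more than that, so other capture product should end close to the ceiling. Even with as much target as Sunday's highest reading, the late share would be 67.6 %, so other capture product leads.

The forecast goes higher: 92 %, 90 % and 92 %, with other capture product ahead, holding that target “forms late and leaks away”.

The flask gives 90.8 %, 93.9 % and 89.3 %, with other capture product ahead: 50.0 % at 12.0 h, equal to the ceiling of 50.0 %, against 5.97 % of target.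

    starting material → intermediate (k = 0.160 /h)
    first nucleophile + intermediate ⇌ target (K = 480 /M, k = 600 /M/h)
    second nucleophile + intermediate → other capture product (k = 13000 /M/h)
    intermediate → solvolysis product (k = 2.90 /h)

The late share stays high because solvolysis drains intermediate and target runs back to it, the two acting together. Taking away solvolysis gives 63.7 %, and taking away the back run gives 67.0 %, against 89.3 % in the flask. The neighbour flask charged with 2.0 mM of second nucleophile has a ceiling of 20.0 %, ends at 20.0 % of other capture product, and its late share falls to 74.2 %.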